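Set the flask beside the cedar run, whose 0.95 equiv of coupling partner matches the flask's 0.950 equiv at twice the substrate charge.

| setting | elm | alder | cedar | flask |
|---|---|---|---|---|
| substrate | 20 mM (fed, over 5.0 h) | 20 mM (fed, over 5.0 h) | 40 mM (fed, over 5.0 h) | 20 mM (fed, over 5.0 h) |
| coupling partner | 1.3 equiv | 2.1 equiv | 0.95 equiv | 0.950 equiv |
| remark | run made earlier; the fed solution adds 0.20 times the starting volume | run made earlier; the fed solution adds 0.20 times the starting volume | run made earlier; the fed solution adds 0.20 times the starting volume | the fed solution adds 0.20 times the starting volume |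
| time |  |  |  | 10 d |

| run | time / d | double product / % | substrate / % |
|---|---|---|---|
| elm | 1.04 | 7.1 | 69.0 |
| elm | 1.25 | 7.9 | 63.8 |
| elm | 2.08 | 12.3 | 49.8 |
| elm | 2.50 | 13.1 | 45.3 |
| elm | 3.00 | 13.9 | 40.0 |
| elm | 5.00 | 15.7 | 26.2 |
| elm | 6.00 | 15.4 | 22.0 |
| alder | 1.04 | 13.0 | 54.9 |
| alder | 1.25 | 15.4 | 47.4 |
| alder | 2.08 | 25.3 | 32.1 |
| alder | 2.50 | 27.6 | 26.1 |
| alder | 3.00 | 29.6 | 21.7 |
| alder | 5.00 | 33.1 | 9.7 |
| alder | 6.00 | 32.9 | 6.6 |
| cedar | 1.04 | 8.4 | 62.0 |
| cedar | 1.67 | 10.2 | 49.2 |
| cedar | 2.50 | 12.1 | 40.6 |
| cedar | 4.00 | 10.6 | 30.8 |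
| cedar | 6.00 | 8.7 | 22.8 |

(standard deviation of a reading: 0.5 percentage points)

* time up to 10 d at which double product stands highest
* the amount of double product, in percent of the substrate charged, at that time

- amounts are per litre of the starting volume; all of the dose is in the solution fed

I reasoned that with the ratio held, doubling both charges doubles the pace of each second-order step, so reaction time to the peak, multiplied by the charge, carries over where every step is second-order. A first-order way back from double product, if there is one, keeps its pace when the charges change, so I took this carry-over as a rough estimate. In cedar, double product read highest at 2.50 d, but the neighbouring readings lay at 1.67 d and 4.00 d, so this peak was a coarse reading. My first round, scaling that time directly, gave 5.00 d. But the feed delivers its substrate on average at its midpoint, so I went round again, counting from 0.104 d. This gave the peak clock 4.79 d, the reaction time to the peak referred to the flask's charge. Adding the flask's half feed back put my peak at 4.90 d. The clock gave no height.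

The forecast said 5 d (3.8 d to 6.5 d) and 8.5% (7.4% to 9.7%): “Cedar peaks near 2.5 d, which suggests about 5 d here.”

The flask peaked at 4.24 d with 9.09%, while single product stood at 39.9%.

    coupling partner + single product ⇌ double product (K = 56.0 M⁻¹, k = 1.30 M⁻¹ h⁻¹)
    substrate + coupling partner → single product (k = 0.880 M⁻¹ h⁻¹)
    substrate + double product → side product (k = 0.660 M⁻¹ h⁻¹)

Its reaction time was 4.14 d, so the clock ran long by a factor 1.16, though inside the 3.13 d to 7.79 d that cedar's neighbouring readings allowed.

For the neighbour flask with 5.0 mM of substrate, the clock gave a peak near 19.3 d, later than 10 d, so its highest should stand at the end. Computed, its best was 3.82%, and at 10.0 d it held 3.82%.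

The numbers in the tables are simulated for an exercise; scatter was added.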